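| flask | acidic substrate | free base | electrophile | capture agent | remark | time |
|---|---|---|---|---|---|---|
| alpha | 20 mM | 18 mM | 24 mM | 1 mM | the very flask that is asked about, followed so far |  |
| theta | 20 mM | 18 mM | 24 mM | 0.67 mM | run made earlier |  |
| flask | 20 mM | 18.0 mM | 24.0 mM | 1.00 mM |  | 15 d |

| run | time / d | target / % | acidic substrate / % |
|---|---|---|---|
| alpha | 0.333 | 47 | 30 |
| alpha | 0.625 | 52 | 25 |
| alpha | 1.67 | 58 | 18 |
| alpha | 3.00 | 53 | 10 |
| alpha | 8.00 | 34 | 12 |
| theta | 0.333 | 48 | 29 |
| theta | 0.833 | 63 | 22 |
| theta | 1.67 | 60 | 15 |
| theta | 4.00 | 49 | 14 |
| theta | 10.0 | 33 | 13 |

(standard deviation of a reading: 2 percentage points)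

- the best time, 15 d at the latest, for target
- the amount of target, in percent of the acidic substrate charged, at that time

In the early times of the alpha run, by 0.333 d, acidic substrate had dropped to 30% and target had risen to 47%, so I first asked how far this could go. Each acidic substrate that reacts takes one free base, and free base was the limiting reagent, at 18.0 mM against 20 mM, with electrophile charged at 24.0 mM. Capture agent removes anion one for one. I therefore carried the room: free base charged less capture agent charged, over acidic substrate charged, which is what target and its isomer share once the free base has reacted away and capture agent has taken its whole charge. In this flask it is 85.0%.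

Did target fill that room? In the alpha run its highest reading was 58%, less than the room, and by 8.00 d it read 34%. I took this to mean that target passes into its isomer while it is still being made, so the top lies where the two rates cross.

Could the theta run help to place that top? Its smaller charge of capture agent, 0.67 mM, shifts the room by 1.7 percentage points, against a scatter of 2 points, so I pooled the runs. Theta's highest reading, 63% at 0.833 d, less that shift gives 61.4%; alpha's is 58% at 1.67 d. I committed to a top between those times and those amounts.

The forecast gave 1.3 d (0.9 d to 1.9 d) and 58% (55% to 61%): “A smooth curve through them peaks near 1.3 d at about 58–59%.” Its amount stands at the lower end of mine.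

The flask gave 61.1% at 1.31 d, by these steps:

    free base → decomposition product (k = 2.00 × 10⁻⁷ /min)
    electrophile + anion → target (k = 0.150 /M/min)
    target ⇌ isomer of the product (K = 1.90, k = 1.30 × 10⁻⁴ /min)
    acidic substrate + free base ⇌ protonated base + anion, settled at all times (K = 2.90)
    anion + capture agent → trapped intermediate (k = 0.330 /M/min)

At that time isomer of the product already stood at 11.6%. By 15.0 d this flask held 30.5% target and 54.8% isomer, together 85.3%, about as much as the room of 85.0%, with 6.53% of the capture agent's own charge still there. A neighbour charged with 34 mM of acidic substrate has a room of 50.0%. Its best was 38.9%, and by 15.0 d its target and isomer together held about as much as that room, 50.2%.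

All runs were generated by integration from invented constants; the scatter is artificial.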